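The data come from a simulation from invented constants; noise was put on by code.

Find where the flask must finish, then how soon it gets there.

in all of them: starting material 0.036 M (in portions, 4)

| charge | second substrate | precatalyst | remark | time |
|---|---|---|---|---|
| dusk | 0.144 M | 0.39 µM | run made earlier; portions every 40 min |  |
| dawn | 0.144 M | 0.62 µM | run made earlier; portions every 40 min |  |
| noon | 0.29 M | 0.28 µM | run made earlier; portions every 40 min |  |
| flask | 0.144 M | 0.28 µM | the portions of starting material follow each other after 40 min, the first at the start | 5.0 d |

- dusk (time / d: starting material / %, target / %, isomer of the product / %): 0.417: 0, 76.7, 23.5; 1.04: 0.3, 76.4, 25.5; 2.08: 0, 76.8, 24.3; 3.00: 0, 75.2, 24.5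
- dawn (time / d: starting material / %, target / %, isomer of the product / %): 0.250: 0, 79.1, 20.0; 0.500: 0.2, 75.9, 23.4; 1.25: 0.5, 76.0, 24.6; 3.00: 0.7, 76.1, 24.7
- noon (time / d: starting material / %, target / %, isomer of the product / %): 0.417: 0, 75.4, 23.8; 1.04: 0.5, 75.6, 24.2; 2.08: 0, 75.6, 24.1; 3.00: 0, 75.4, 24.5

(readings scatter by 0.5 percentage points)

- the reaction counts as stopped when no species that holds the starting material changes by six tenths of a point or more over the second half of the time

1. the state of affairs at 5.0 d: stopped, and by what, or still going (it is still moving / forward and back rates have come level / the second substrate has run out first / no working catalyst is left / all of the starting material has reacted)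
2. part of the starting material gone at 5.0 d
3. the target standing at 5.0 d, as a percentage of the starting material charged
4. the isomer of the product standing at 5.0 d, as a percentage of the starting material charged

Start with the noon run at 3.00 d. Divide target by target plus isomer of the product to get 75.5 %, and call this the plateau share, the target's part of the two products once they stop moving. Now take a second way: the dawn run, with twice the precatalyst and half the second substrate, gives 75.5 % at 3.00 d. The charges differ, so this agreement is a real check. The ways part at the first dawn reading, 0.250 d, which gives 79.8 %, higher than the plateau share. That reading cheats: the dawn target falls to 75.9 % by 0.500 d while its isomer of the product climbs to 23.4 %, so those products were still moving.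

Next, the speed. The dusk run, with the second substrate of the flask, reads 0 % starting material at 0.417 d. If the rate follows precatalyst, the flask needs about 0.581 d, far less than 5.0 d. Taken one for one, starting material is the limiting reagent, at a quarter of the second substrate. My reckoning is therefore that the flask stops with its starting material at 0 %, as in that dusk reading, and with 75.5 % target and 24.5 % isomer of the product.

The forecast says: forward and back rates have come level, with 100 % conversion, 75.7 % target and 24.3 % isomer of the product. Its ground: “A common plateau independent of loading means equilibrium, not catalyst death or substrate exhaustion”. We differ on what stops the flask.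

By 5.0 d the flask stands thus: all of the starting material has reacted, with 100 % conversion, 75.8 % target and 24.2 % isomer of the product. Of their charges in the flask, 0 % of the starting material remains, less than the 75 % of the second substrate.

    starting material + enzyme ⇌ starting complex (K = 63.0 M⁻¹, k = 2.80 × 10⁷ M⁻¹ h⁻¹)
    target ⇌ isomer of the product (K = 0.320, k = 0.120 h⁻¹)
    second substrate + starting complex ⇌ ternary complex (K = 5.40 M⁻¹, k = 9.80 × 10⁵ M⁻¹ h⁻¹)
    precatalyst → enzyme (k = 0.420 h⁻¹)
    ternary complex → enzyme + target (k = 4.90 × 10⁵ h⁻¹)

Carry the plateau share, a reading with its scatter, to the neighbour flask charged with 4.8 × 10⁻⁷ M of precatalyst: it puts 75.5 % of the products there as target. That neighbour flask stands at 75.8 % target and 24.2 % isomer of the product at 5.00 d.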